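## Retrosynthetic overview

1. Lactone ring O1–C2(=O)–C3–C4–C5: the C4–OH / C5–O1 pair is traced back to anti addition of two oxygens to a (Z)-C4=C5 alkene. An epoxide oxygen stays on C4, and the acyl oxygen enters C5 with inversion; this lactone is the last ring to form.
2. C4=C5 is made by ring-closing metathesis inside a seven-membered lactone in which the acyl carbon C2 is parked on the tertiary side-chain oxygen at C2′. This O–C2 ester bond and its ring are absent from the target and are cleaved when the acyl group moves on to O1.
3. Enabling feature: the tertiary hydroxyl at C2′ lies 1,3 to C5 (C5–C1′–C2′–OH), so C2 can acylate either oxygen. A ring of seven (O, C2, C3, C4, C5, C1′, C2′) admits only a cis ring alkene, which after anti opening gives the required relative configuration at C4/C5 (OH cis to the side chain).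
4. C2′ (R) comes from (R)-2-methylglycidol by two Cu-catalysed epoxide openings (isopropenyl, then the arylalkyl chain). The absolute configuration at C4/C5 is set by a catalyst-controlled epoxidation, because the remote C2′ centre (methyl versus n-alkyl) cannot bias it.
5. Ring order: oxepinone (step 6) → fused oxirane (step 7) → oxolanone with loss of the seven-membered ring (step 8); the benzyl ether on the phenol is removed last.

Key step: step 6

Remark: atoms are numbered as in the lactone (O1, C2 carbonyl, C3, C4 carbinol, C5 quaternary; side chain C1′, C2′ carbinol); (R)-2-methylglycidol, 4-(benzyloxy)phenylmagnesium bromide solution and but-3-enoyl chloride are taken to be purchasable, and the phenol is carried as its benzyl ether.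

## Route

Step 1
Reactants: 1 (R)-2-methylglycidol; 2 isopropenylmagnesium bromide
Product: 4 (S)-2,4-dimethylpent-4-ene-1,2-diol, via bromomagnesium alkoxide of 1 3 (not isolated)
Conditions: 2 (2.5 equiv), CuI (10 mol %), THF, −30 → 0 °C; then H2O
Reagents that add atoms: none
Why: Cu-catalysed SN2 opening of the 2,2-disubstituted epoxide at its CH2 carbon by the alkenyl Grignard reagent (the first equivalent only deprotonates the hydroxyl group); the quaternary stereocentre is not involved, its descriptor changing from R to S only through the priority rules.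

Step 2
Reactants: 4 (S)-2,4-dimethylpent-4-ene-1,2-diol
Product: 6 (S)-2-methyl-2-(2-methylprop-2-en-1-yl)oxirane, via primary monotosylate 5 (not isolated)
Conditions: NaH (2.2 equiv), 1-(p-toluenesulfonyl)imidazole (1.05 equiv), THF, 0 °C → rt
Reagents that add atoms: none
Why: Selective sulfonylation of the primary alkoxide and intramolecular Williamson etherification by the tertiary alkoxide (3-exo-tet) place the epoxide on the other arm; no bond to the stereocentre is broken.

Step 3
Reactants: 7 4-(benzyloxy)phenylmagnesium bromide; 8 1,8-dibromooctane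
Product: 9 1-(benzyloxy)-4-(8-bromooctyl)benzene
Conditions: 8 (3 equiv), Li2CuCl4 (3 mol %), THF, 0 °C; excess 8 removed by distillation
Reagents that add atoms: none
Why: Cu-catalysed cross-coupling of an aryl Grignard reagent with a primary alkyl bromide (Kochi-type coupling); the excess of dibromide keeps double arylation low.

Step 4
Reactants: 9 1-(benzyloxy)-4-(8-bromooctyl)benzene; 6 (S)-2-methyl-2-(2-methylprop-2-en-1-yl)oxirane
Product: 11 (R)-13-[4-(benzyloxy)phenyl]-2,4-dimethyltridec-1-en-4-ol, via {8-[4-(benzyloxy)phenyl]octyl}magnesium bromide 10 (not isolated)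
Conditions: Mg, THF, 40 °C; then 6, CuI (10 mol %), THF, −30 → 0 °C; then H2O
Reagents that add atoms: none
Why: Cu-catalysed opening of the 2,2-disubstituted epoxide at the CH2 carbon by a primary alkyl Grignard reagent gives the tertiary carbinol, whose configuration (C2′ of the target, R) is carried over unchanged from 1.

Step 5
Reactants: 11 (R)-13-[4-(benzyloxy)phenyl]-2,4-dimethyltridec-1-en-4-ol; 12 but-3-enoyl chloride
Product: 14 (R)-13-[4-(benzyloxy)phenyl]-2,4-dimethyltridec-1-en-4-yl but-3-enoate, via lithium alkoxide of 11 13 (not isolated)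
Conditions: n-BuLi (1.05 equiv), THF, −78 °C; then 12 (1.2 equiv), −78 → 0 °C
Reagents that add atoms: none
Why: O-acylation of a hindered tertiary lithium alkoxide with an acyl chloride (nucleophilic acyl substitution, or addition to the vinylketene that the alkoxide may generate, both leading to the β,γ-unsaturated ester) at low temperature without amine base, so that the double bond stays out of conjugation.

Step 6
Reactants: 14 (R)-13-[4-(benzyloxy)phenyl]-2,4-dimethyltridec-1-en-4-yl but-3-enoate
Product: 15 (R)-7-{9-[4-(benzyloxy)phenyl]nonyl}-5,7-dimethyl-6,7-dihydrooxepin-2(3H)-one (ring double bond C4=C5, cis)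
Conditions: second-generation Grubbs catalyst RuCl2(=CHPh)(PCy3)(H2IMes) (5–10 mol %, in two portions), 1,4-benzoquinone (10 mol %), toluene (2 mM), 80 °C, argon sparge
Reagents that add atoms: none
Why: The ruthenium alkylidene first engages the unhindered monosubstituted vinyl group of the but-3-enoate and then closes onto the 1,1-disubstituted methallyl alkene by [2+2] cycloaddition and cycloreversion, releasing ethene (ring-closing olefin metathesis; closest precedent: closure of trisubstituted cycloalkenes and of seven-membered unsaturated lactones with second-generation ruthenium catalysts). One ring is closed, the seven-membered lactone, by olefin metathesis at C4=C5, the other ring atoms (O, C2, C3, C1′, C2′) being in place beforehand. No stereocentre is created; the step fixes the alkene geometry, which can only be cis (Z) in a ring of seven, and this geometry is the latent relative configuration of C4/C5 because the two oxygens are later added anti. The step needs cyclisation to win over oligomerisation, and the β,γ-double bond to stay out of conjugation (a conjugated isomer would close a six-membered lactone with loss of propene). The quaternary C2′ (Thorpe–Ingold effect) together with high dilution secures the first, and 1,4-benzoquinone as scavenger of ruthenium hydrides the second. The stereocentre at C2′ is remote from both alkenes and is not affected.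

Step 7
Reactants: 15 (R)-7-{9-[4-(benzyloxy)phenyl]nonyl}-5,7-dimethyl-6,7-dihydrooxepin-2(3H)-one
Product: 16 (1S,5R,7R)-5-{9-[4-(benzyloxy)phenyl]nonyl}-5,7-dimethyl-4,8-dioxabicyclo[5.1.0]octan-3-one (cis-fused epoxy lactone; S at C4 and R at C5 in lactone numbering)
Conditions: L-series Shi ketone (1,2:4,5-di-O-isopropylidene-β-L-erythro-2,3-hexodiulo-2,6-pyranose, from L-sorbose, 0.3 equiv), Oxone (2KHSO5·KHSO4·K2SO4), K2CO3, Bu4NHSO4 (5 mol %), Na2B4O7/Na2EDTA buffer (pH about 10.5), MeCN/dimethoxymethane, 0 °C
Reagents that add atoms: potassium peroxymonosulfate (active component of Oxone), [K+].[O-]S(=O)(=O)OO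
Why: Shi asymmetric epoxidation (chiral dioxirane, spiro transition state) of a trisubstituted alkene: syn delivery of oxygen makes the cis-fused oxirane, and the face is chosen by the catalyst and not by the remote C2′ centre, the L-series ketone being the one predicted to give S at C4 and R at C5.

Step 8
Reactants: 16 (1S,5R,7R)-5-{9-[4-(benzyloxy)phenyl]nonyl}-5,7-dimethyl-4,8-dioxabicyclo[5.1.0]octan-3-one
Product: 17 (4S,5S)-5-{(2R)-11-[4-(benzyloxy)phenyl]-2-hydroxy-2-methylundecyl}-4-hydroxy-5-methyloxolan-2-one
Conditions: TsOH·H2O (0.1 equiv), THF/H2O (10:1), 0 °C → rt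
Reagents that add atoms: water, O
Why: Acid-catalysed anti opening of the trisubstituted epoxide at its tertiary carbon by the neighbouring acyl oxygen (epoxy-ester participation, as in the lactonisation of β,γ-epoxy esters) with hydrolytic release of the tertiary side-chain hydroxyl: C5 is set by inversion (R to S), C4 keeps its oxygen and configuration, and the five-membered lactone is the thermodynamic resting place of the acyl group.

Step 9
Reactants: 17 (4S,5S)-5-{(2R)-11-[4-(benzyloxy)phenyl]-2-hydroxy-2-methylundecyl}-4-hydroxy-5-methyloxolan-2-one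
Product: 18 (4S,5S)-4-hydroxy-5-[(2R)-2-hydroxy-11-(4-hydroxyphenyl)-2-methylundecyl]-5-methyloxolan-2-one (CNP0245239.1)
Conditions: H2 (1 atm), Pd/C (10 wt %), EtOAc, rt
Reagents that add atoms: none
Why: Catalytic hydrogenolysis of the benzyl aryl ether under neutral conditions; the lactone and the hydroxyl groups are inert and no stereocentre is touched.

## Compound list

1 | (R)-2-methylglycidol, [(2R)-2-methyloxiran-2-yl]methanol | C[C@@]1(CO)CO1 | starting material
2 | isopropenylmagnesium bromide (prop-1-en-2-ylmagnesium bromide) | CC(=C)[Mg]Br | starting material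
3 | bromomagnesium alkoxide of 1 | C[C@@]1(CO[Mg]Br)CO1 | intermediate
4 | (S)-2,4-dimethylpent-4-ene-1,2-diol | C[C@@](O)(CO)CC(C)=C | intermediate
5 | (S)-2-hydroxy-2,4-dimethylpent-4-en-1-yl 4-methylbenzenesulfonate (primary monotosylate) | C[C@@](O)(COS(=O)(=O)c1ccc(C)cc1)CC(C)=C | intermediate
6 | (S)-2-methyl-2-(2-methylprop-2-en-1-yl)oxirane | C[C@@]1(CO1)CC(C)=C | intermediate
7 | 4-(benzyloxy)phenylmagnesium bromide | Br[Mg]c1ccc(OCc2ccccc2)cc1 | starting material
8 | 1,8-dibromooctane | BrCCCCCCCCBr | starting material
9 | 1-(benzyloxy)-4-(8-bromooctyl)benzene | BrCCCCCCCCc1ccc(OCc2ccccc2)cc1 | intermediate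
10 | {8-[4-(benzyloxy)phenyl]octyl}magnesium bromide | Br[Mg]CCCCCCCCc1ccc(OCc2ccccc2)cc1 | intermediate
11 | (R)-13-[4-(benzyloxy)phenyl]-2,4-dimethyltridec-1-en-4-ol | C[C@@](O)(CCCCCCCCCc1ccc(OCc2ccccc2)cc1)CC(C)=C | intermediate
12 | but-3-enoyl chloride | C=CCC(Cl)=O | starting material
13 | lithium alkoxide of 11 | C[C@@](O[Li])(CCCCCCCCCc1ccc(OCc2ccccc2)cc1)CC(C)=C | intermediate
14 | (R)-13-[4-(benzyloxy)phenyl]-2,4-dimethyltridec-1-en-4-yl but-3-enoate | C[C@@](OC(=O)CC=C)(CCCCCCCCCc1ccc(OCc2ccccc2)cc1)CC(C)=C | intermediate
15 | (R)-7-{9-[4-(benzyloxy)phenyl]nonyl}-5,7-dimethyl-6,7-dihydrooxepin-2(3H)-one, ring alkene cis | C[C@@]1(CCCCCCCCCc2ccc(OCc3ccccc3)cc2)C/C(C)=C\CC(=O)O1 | intermediate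
16 | (1S,5R,7R)-5-{9-[4-(benzyloxy)phenyl]nonyl}-5,7-dimethyl-4,8-dioxabicyclo[5.1.0]octan-3-one | C[C@@]1(CCCCCCCCCc2ccc(OCc3ccccc3)cc2)C[C@@]2(C)O[C@H]2CC(=O)O1 | intermediate
17 | (4S,5S)-5-{(2R)-11-[4-(benzyloxy)phenyl]-2-hydroxy-2-methylundecyl}-4-hydroxy-5-methyloxolan-2-one | C[C@@](O)(CCCCCCCCCc1ccc(OCc2ccccc2)cc1)C[C@]1(C)OC(=O)C[C@@H]1O | intermediate
18 | (4S,5S)-4-hydroxy-5-[(2R)-2-hydroxy-11-(4-hydroxyphenyl)-2-methylundecyl]-5-methyloxolan-2-one | C[C@@](O)(CCCCCCCCCc1ccc(O)cc1)C[C@]1(C)OC(=O)C[C@@H]1O | target

## Step count and risks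

Total step count: 9. Longest linear sequence: 8 steps (1, 2, 4, 5, 6, 7, 8, 9); step 3 prepares the side-chain bromide that enters at step 4.

**Step 6 (ring-closing metathesis).** The closure of a trisubstituted alkene in a seven-membered lactone may be slow, so that oligomerisation by cross-metathesis or migration of the β,γ-double bond into conjugation takes over. The fallback replaces the acyl tether by a boron tether that closes a six-membered ring; it sets out from 11.
- Transesterification of 11 with dibutyl vinylboronate (toluene, butanol removed) should give the mixed boronic ester butyl (R)-13-[4-(benzyloxy)phenyl]-2,4-dimethyltridec-1-en-4-yl ethenylboronate F1.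
- Ring-closing metathesis of F1 with the same second-generation Grubbs catalyst, followed by aqueous work-up, should give the cyclic alkenylboronic half-ester (6R)-6-{9-[4-(benzyloxy)phenyl]nonyl}-4,6-dimethyl-5,6-dihydro-2H-1,2-oxaborinin-2-ol F2, again with the ring-enforced cis geometry.
- Suzuki–Miyaura coupling with ethyl bromoacetate (Pd(OAc)2, P(1-naphthyl)3, K3PO4, THF) should give, with retention of alkene geometry, ethyl (3Z,6R)-15-[4-(benzyloxy)phenyl]-6-hydroxy-4,6-dimethylpentadec-3-enoate F3.
- Epoxidation under the conditions of step 7 should give ethyl 2-[(2S,3R)-3-{(2R)-11-[4-(benzyloxy)phenyl]-2-hydroxy-2-methylundecyl}-3-methyloxiran-2-yl]acetate F4, and the acid treatment of step 8 should close it with inversion at the tertiary carbon to 17, where the route is rejoined.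

**Step 7 (epoxidation).** The catalyst may discriminate the faces of a ring alkene that carries only a methyl group poorly, and the buffered aqueous medium may open or isomerise the β,γ-unsaturated lactone. The fallback gives up reagent control in favour of separation; it sets out from 15. Epoxidation with 3-chloroperbenzoic acid (NaHCO3, CH2Cl2, 0 °C) should give both cis-epoxides. Because of the stereocentre at C2′ these are diastereomers, 16 and (1R,5R,7S)-5-{9-[4-(benzyloxy)phenyl]nonyl}-5,7-dimethyl-4,8-dioxabicyclo[5.1.0]octan-3-one F5, separable by chromatography. F5 is discarded and the route is rejoined at 16.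

**Step 8 (acyl transfer with epoxide opening).** Ionisation at the tertiary carbon may escape capture by the acyl oxygen, leading to elimination to allylic alcohols, hydride shift to a ketone, or partial loss of the inversion at C5. The fallback separates ester cleavage from epoxide opening; it sets out from 16. Saponification (LiOH, THF/H2O, 0 °C) and careful acidification should give the open-chain 2-[(2S,3R)-3-{(2R)-11-[4-(benzyloxy)phenyl]-2-hydroxy-2-methylundecyl}-3-methyloxiran-2-yl]acetic acid F6. Its free, conformationally unconstrained carboxyl group should then open the epoxide at the tertiary carbon in a five-membered lactonisation (camphorsulfonic acid, 5 mol %, CH2Cl2, 0 °C), again with inversion, to give 17, where the route is rejoined.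

Further compounds
F1 | step 6 | butyl (R)-13-[4-(benzyloxy)phenyl]-2,4-dimethyltridec-1-en-4-yl ethenylboronate | C[C@@](OB(C=C)OCCCC)(CCCCCCCCCc1ccc(OCc2ccccc2)cc1)CC(C)=C
F2 | step 6 | (6R)-6-{9-[4-(benzyloxy)phenyl]nonyl}-4,6-dimethyl-5,6-dihydro-2H-1,2-oxaborinin-2-ol | C[C@@]1(CCCCCCCCCc2ccc(OCc3ccccc3)cc2)CC(C)=CB(O)O1
F3 | step 6 | ethyl (3Z,6R)-15-[4-(benzyloxy)phenyl]-6-hydroxy-4,6-dimethylpentadec-3-enoate | C[C@@](O)(CCCCCCCCCc1ccc(OCc2ccccc2)cc1)C/C(C)=C\CC(=O)OCC
F4 | step 6 | ethyl 2-[(2S,3R)-3-{(2R)-11-[4-(benzyloxy)phenyl]-2-hydroxy-2-methylundecyl}-3-methyloxiran-2-yl]acetate | C[C@@](O)(CCCCCCCCCc1ccc(OCc2ccccc2)cc1)C[C@@]1(C)O[C@H]1CC(=O)OCC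
F5 | step 7 | (1R,5R,7S)-5-{9-[4-(benzyloxy)phenyl]nonyl}-5,7-dimethyl-4,8-dioxabicyclo[5.1.0]octan-3-one | C[C@@]1(CCCCCCCCCc2ccc(OCc3ccccc3)cc2)C[C@]2(C)O[C@@H]2CC(=O)O1
F6 | step 8 | 2-[(2S,3R)-3-{(2R)-11-[4-(benzyloxy)phenyl]-2-hydroxy-2-methylundecyl}-3-methyloxiran-2-yl]acetic acid | C[C@@](O)(CCCCCCCCCc1ccc(OCc2ccccc2)cc1)C[C@@]1(C)O[C@H]1CC(=O)O
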